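The plan cuts the bond between C5 of the butenolide ring (O1, C2–C5), the only stereocentre, and the first CH2 of the C15 side chain. C5 carries the ring oxygen O1 and is allylic to C3=C4, so a radical there is planar and delocalised over the whole 2-oxofuran ring. The key step uses this. A nickel/pybox-catalysed enantioconvergent Negishi coupling joins a racemic 5-bromobutenolide, obtained by Wohl–Ziegler bromination of the achiral parent lactone, with the complete ester-bearing alkylzinc iodide. It forms the C5–CH2 bond and sets (R)-C5 in one operation. Both acids travel as tert-butyl esters and are freed by acid, never base.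

Key step: step 5

Remark: in the text the ring is numbered O1, C2 (lactone C=O), C3 (CH3), C4 (carboxyl), C5 (stereocentre), which is C2 of the systematic names; the sense of induction of the pybox ligand on this substrate cannot be taken from precedent, so the (S,S)-ligand is written on the assumption that it gives (R)-C5, and its equally available mirror image replaces it, with nothing else changed, if a pilot run shows the opposite.

Step 1
Reactants: 1 3-bromo-2-oxopropanoic acid (bromopyruvic acid)
Product: 2 tert-butyl 3-bromo-2-oxopropanoate
Conditions: Cl3CC(=NH)OtBu (2 equiv), cyclohexane/CH2Cl2, rt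
Reagents that add atoms: tert-butyl 2,2,2-trichloroacetimidate, CC(C)(C)OC(=N)C(Cl)(Cl)Cl
Why: Trichloroacetimidate esterification: the strongly acidic α-keto acid protonates the imidate, which passes a tert-butyl cation to the carboxylate without any base, so the base-sensitive α-bromo ketone should survive.

Step 2
Reactants: 2 tert-butyl 3-bromo-2-oxopropanoate; 3 2-(diethoxyphosphoryl)propanoic acid (racemic)
Product: 5 tert-butyl 4-methyl-5-oxo-2,5-dihydrofuran-3-carboxylate, via phosphonate keto ester 4 (not isolated)
Conditions: 3, Cs2CO3 (1.0 equiv), MeCN, 0 °C; add 2; then Cs2CO3 (1.1 equiv), 0 °C to rt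
Reagents that add atoms: none
Why: Carboxylate SN2 alkylation by the α-bromo ketone gives 4, and an intramolecular Horner–Wadsworth–Emmons olefination of its very electrophilic α-keto ester carbonyl closes the five-membered lactone, in which C2 and C5 can only stand cis on C3=C4.

Step 3
Reactants: 5 tert-butyl 4-methyl-5-oxo-2,5-dihydrofuran-3-carboxylate
Product: 6 tert-butyl 2-bromo-4-methyl-5-oxo-2,5-dihydrofuran-3-carboxylate (racemic 5-bromobutenolide)
Conditions: NBS (1.0 equiv), AIBN (5 mol %), PhCF3, 85 °C
Reagents that add atoms: N-bromosuccinimide, O=C1CCC(=O)N1Br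
Why: Wohl–Ziegler bromination: hydrogen abstraction should take place at C5, whose radical is allylic and supported by O1, as in the standard NBS bromination of 3-methylfuran-2(5H)-one to its 5-bromide, and the racemic nature of 6 is of no consequence for step 5.

Step 4
Reactants: 7 16-(tert-butoxy)-16-oxohexadecanoic acid (hexadecanedioic acid mono-tert-butyl ester)
Product: 9 tert-butyl 15-iodopentadecanoate, via acyl hypoiodite 8 (not isolated)
Conditions: PhI(OAc)2 (0.6 equiv), I2 (0.6 equiv), cyclohexane, tungsten lamp, reflux
Reagents that add atoms: iodine, II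
Why: Hunsdiecker-type iododecarboxylation: ligand exchange on trivalent iodine and reaction with I2 give 8, whose O–I bond is cleaved by light, CO2 is lost and the primary radical is trapped by iodine, while the tert-butyl ester is inert.

Step 5
Reactants: 6 tert-butyl 2-bromo-4-methyl-5-oxo-2,5-dihydrofuran-3-carboxylate (racemic); 9 tert-butyl 15-iodopentadecanoate
Product: 11 tert-butyl (2R)-2-[15-(tert-butoxy)-15-oxopentadecyl]-4-methyl-5-oxo-2,5-dihydrofuran-3-carboxylate, via alkylzinc iodide 10 (not isolated)
Conditions: 9 (1.5 equiv), Zn dust (TMSCl-activated), DMA, 40 °C, decant from excess Zn; add to 6, NiCl2·glyme (10 mol %), (S,S)-CH2CH2Ph-pybox (13 mol %), DMA/DMF, −10 °C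
Reagents that add atoms: zinc, [Zn] (held only in intermediate 10)
Why: Proposed new method: monovalent nickel–pybox abstracts bromine from either enantiomer of 6 to give the planar 5-oxo-2,5-dihydrofuran-2-yl radical (spin shared by C5, C3 and the C2 carbonyl oxygen, supported by the lone pair of O1), which erases the configuration of 6; this radical is captured by the divalent alkylnickel species that arises from 10 by transmetalation, and reductive elimination from trivalent nickel forms the C5–CH2 bond. The closest known reaction types are the nickel/pybox-catalysed enantioconvergent Negishi alkylation of racemic secondary allylic chlorides, γ-chloro-α,β-unsaturated esters among them, and the nickel-catalysed enantioconvergent alkylation of racemic 1-haloalkyl esters; 6 holds both motifs in one ring, but 5-halobutenolides have not been shown in such couplings. No ring is closed. The C5 stereocentre is set under catalyst control by the C2-symmetric pybox ligand, probably helped by contact of the C4 ester carbonyl with nickel, in the capture and reductive elimination events. The step needs C5 over C3 regioselectivity, secured because C3 is fully substituted and bond formation there would cost the conjugation of C3=C4 with both carbonyl groups, and it needs chemoselectivity, secured by the low basicity and nucleophilicity of 10 towards the lactone, the two tert-butyl esters and the C5–H of 11. The uncatalysed racemic substitution of 6 by 10 is held back by the low temperature.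

Step 6
Reactants: 11 tert-butyl (2R)-2-[15-(tert-butoxy)-15-oxopentadecyl]-4-methyl-5-oxo-2,5-dihydrofuran-3-carboxylate
Product: 12 (2R)-2-(14-carboxytetradecyl)-4-methyl-5-oxo-2,5-dihydrofuran-3-carboxylic acid (target)
Conditions: TFA/CH2Cl2, 0 °C to rt
Reagents that add atoms: none
Why: Acidolysis of tert-butyl esters (alkyl–oxygen cleavage via the tert-butyl cation) frees both acids, and as no base is present the lactone stays closed and the C5–H is not exchanged, so the (R)-configuration is kept.

Compound list
1 | 3-bromo-2-oxopropanoic acid (bromopyruvic acid) | OC(=O)C(=O)CBr | starting material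
2 | tert-butyl 3-bromo-2-oxopropanoate | CC(C)(C)OC(=O)C(=O)CBr | intermediate
3 | 2-(diethoxyphosphoryl)propanoic acid (racemic) | CCOP(=O)(OCC)C(C)C(=O)O | starting material
4 | tert-butyl 3-{[2-(diethoxyphosphoryl)propanoyl]oxy}-2-oxopropanoate (not isolated) | CCOP(=O)(OCC)C(C)C(=O)OCC(=O)C(=O)OC(C)(C)C | intermediate
5 | tert-butyl 4-methyl-5-oxo-2,5-dihydrofuran-3-carboxylate | CC1=C(C(=O)OC(C)(C)C)COC1=O | intermediate
6 | tert-butyl 2-bromo-4-methyl-5-oxo-2,5-dihydrofuran-3-carboxylate (racemic) | CC1=C(C(=O)OC(C)(C)C)C(Br)OC1=O | intermediate
7 | 16-(tert-butoxy)-16-oxohexadecanoic acid | OC(=O)CCCCCCCCCCCCCCC(=O)OC(C)(C)C | starting material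
8 | 16-(tert-butoxy)-16-oxohexadecanoyl hypoiodite (not isolated) | IOC(=O)CCCCCCCCCCCCCCC(=O)OC(C)(C)C | intermediate
9 | tert-butyl 15-iodopentadecanoate | ICCCCCCCCCCCCCCC(=O)OC(C)(C)C | intermediate
10 | [15-(tert-butoxy)-15-oxopentadecyl]zinc iodide (not isolated) | I[Zn]CCCCCCCCCCCCCCC(=O)OC(C)(C)C | intermediate
11 | tert-butyl (2R)-2-[15-(tert-butoxy)-15-oxopentadecyl]-4-methyl-5-oxo-2,5-dihydrofuran-3-carboxylate | CC1=C(C(=O)OC(C)(C)C)[C@@H](CCCCCCCCCCCCCCC(=O)OC(C)(C)C)OC1=O | intermediate
12 | (2R)-2-(14-carboxytetradecyl)-4-methyl-5-oxo-2,5-dihydrofuran-3-carboxylic acid | CC1=C(C(=O)O)[C@@H](CCCCCCCCCCCCCCC(=O)O)OC1=O | target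

Total step count: 6. Longest linear sequence: 5 (steps 1, 2, 3, 5, 6).

Steps most likely to fail

Step 5 (labelled step).
- The coupling may suffer from poor facial discrimination in the capture of the flat radical.
- The long-lived radical may dimerise.
- Halogen–zinc exchange may reduce the C–Br bond.
- Uncatalysed racemic substitution may compete.

The fallback makes the same bond by known polar chemistry. It sets out from 6 and 9 and comes back at 11. Bromide 6 is hydrolysed (H2O/dioxane, 60 °C) to the pseudo-acid tert-butyl 2-hydroxy-4-methyl-5-oxo-2,5-dihydrofuran-3-carboxylate F1. Its ring-opened carboxylate is O-methylated (MeI, K2CO3, DMF) to the aldehyde 1-tert-butyl 4-methyl (2E)-2-formyl-3-methylbut-2-enedioate F2. Iodide 9 is converted by iodine–zinc exchange (Et2Zn, CuI cat., 50 °C, then vacuum) into bis[15-(tert-butoxy)-15-oxopentadecyl]zinc F3. F3 is then added to F2 by catalytic asymmetric dialkylzinc addition (Ti(OiPr)4, (1S,2S)-1,2-bis(trifluoromethanesulfonamido)cyclohexane 8 mol %, toluene, −20 °C). The alkyl group should go to the Re face of the aldehyde and give the alkoxide of 1-tert-butyl 4-methyl (2E)-2-[(1R)-16-(tert-butoxy)-1-hydroxy-16-oxohexadecyl]-3-methylbut-2-enedioate F4. This alkoxide lactonises in the flask onto the cis methyl ester to give 11. The tandem addition/lactonisation is of the kind known for 2-formylbenzoates.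

Step 3. Hydrogen abstraction may compete at the C3 methyl group, which is also allylic. A second bromination at C5 or acid-induced loss of the tert-butyl ester may follow. The fallback replaces the radical process by an ionic one. It sets out from 5 and comes back at 6. Soft enolisation (TBSOTf, Et3N, CH2Cl2, 0 °C) gives tert-butyl 5-[(tert-butyldimethylsilyl)oxy]-4-methylfuran-3-carboxylate F5. Br2 (CH2Cl2, −78 °C) should attack this furan at its only free α-position, C5, with loss of the silyl group.

Step 2. Base may enolise the acyloxy keto ester or cause self-condensation of the bromopyruvate faster than the olefination closes the ring. The fallback forms C3–C4 under reductive, non-basic conditions. It sets out from 2 and comes back at 5. Bromide 2 is alkylated by the carboxylate of 2-bromopropanoic acid (KHCO3, DMF, 0 °C) to give tert-butyl 3-[(2-bromopropanoyl)oxy]-2-oxopropanoate F6. An intramolecular Reformatsky reaction (activated Zn, THF) gives tert-butyl 3-hydroxy-4-methyl-5-oxooxolane-3-carboxylate F7. Treatment with MsCl/Et3N forms tert-butyl 3-(methanesulfonyloxy)-4-methyl-5-oxooxolane-3-carboxylate F8, which undergoes E1cB elimination in the same flask to give 5.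

Further compounds
F1 | step 5 | tert-butyl 2-hydroxy-4-methyl-5-oxo-2,5-dihydrofuran-3-carboxylate (racemic) | CC1=C(C(=O)OC(C)(C)C)C(O)OC1=O
F2 | step 5 | 1-tert-butyl 4-methyl (2E)-2-formyl-3-methylbut-2-enedioate | COC(=O)/C(C)=C(\C=O)C(=O)OC(C)(C)C
F3 | step 5 | bis[15-(tert-butoxy)-15-oxopentadecyl]zinc | CC(C)(C)OC(=O)CCCCCCCCCCCCCC[Zn]CCCCCCCCCCCCCCC(=O)OC(C)(C)C
F4 | step 5 | 1-tert-butyl 4-methyl (2E)-2-[(1R)-16-(tert-butoxy)-1-hydroxy-16-oxohexadecyl]-3-methylbut-2-enedioate | COC(=O)/C(C)=C(\[C@H](O)CCCCCCCCCCCCCCC(=O)OC(C)(C)C)C(=O)OC(C)(C)C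
F5 | step 3 | tert-butyl 5-[(tert-butyldimethylsilyl)oxy]-4-methylfuran-3-carboxylate | Cc1c(O[Si](C)(C)C(C)(C)C)occ1C(=O)OC(C)(C)C
F6 | step 2 | tert-butyl 3-[(2-bromopropanoyl)oxy]-2-oxopropanoate (racemic) | CC(Br)C(=O)OCC(=O)C(=O)OC(C)(C)C
F7 | step 2 | tert-butyl 3-hydroxy-4-methyl-5-oxooxolane-3-carboxylate (racemic, mixture of diastereomers) | CC1C(=O)OCC1(O)C(=O)OC(C)(C)C
F8 | step 2 | tert-butyl 3-(methanesulfonyloxy)-4-methyl-5-oxooxolane-3-carboxylate | CC1C(=O)OCC1(OS(C)(=O)=O)C(=O)OC(C)(C)C
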